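Ring A is disconnected from a preformed 2-aryl-4-pyranone (rings C and B). One photochemical Wolff benzannulation of a pyranonyl α-diazo ketone with a siloxyalkyne forms C8a–C8, C8–C7, C6–C5 and C5–C4a. The step exploits the fusion of the phloroglucinol ring A to the pyranone at C4a–C8a: the pyranone C2=C3 bond becomes C8a=C4a, O1 is already in place, O5 emerges as the free chelated phenol, O7 as a silyl ether, and C8 arrives bearing its side chain. The precursor is a 2-acyl-6-aryl-4-pyranone whose α-diazo carbon carries the (R)-2-silyloxy-3-methylbut-3-enyl chain, set by an auxiliary-controlled acetate aldol with methacrolein.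

Key step: step 13

Remarks on the chemistry (assumptions):
- The carbinol centre of the target is read as R (O > isopropenyl > CH2Ar); every intermediate keeps this descriptor because the CH2 branch never outranks isopropenyl.
- The ring B phenol is carried as its TIPS ether, not a TBS ether, because an aryl TBS ether is at risk in the base and acid steps that build the pyranone. Fluoride still removes all silyl groups in one operation.
- (Triisopropylsilyloxy)ethyne is not taken to be a catalogue compound and is made in steps 11 and 12. Chloroacetaldehyde is used as the anhydrous monomer, freshly obtained from its commercial aqueous solution.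
- (R)-HYTRA, N-methoxy-N-methylacetamide, diethyl oxalate and methacrolein are taken as commercial.

Step 1
Reactants: 1 4'-hydroxyacetophenone
Product: 2 1-[4-(triisopropylsilyloxy)phenyl]ethan-1-one
Conditions: TIPSCl, imidazole, DMF, 23 °C
Reagents that add atoms: triisopropylsilyl chloride, CC(C)[Si](Cl)(C(C)C)C(C)C
Why: Standard phenol silylation gives an aryl TIPS ether that should tolerate the amide bases, the Grignard reagent, irradiation and heating ahead and falls to fluoride at the end.

Step 2
Reactants: 2 1-[4-(triisopropylsilyloxy)phenyl]ethan-1-one; 3 N-methoxy-N-methylacetamide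
Product: 4 1-[4-(triisopropylsilyloxy)phenyl]butane-1,3-dione
Conditions: LiN(SiMe3)2 (2.2 equiv), THF, −78 °C; then 3, −78 → 23 °C; aq. NH4Cl
Reagents that add atoms: none
Why: Crossed Claisen-type C-acylation of the lithium enolate of 2 by the Weinreb amide, with the second equivalent of base holding the diketone as its enolate, avoids the alkoxide that would threaten the aryl silyl ether.

Step 3
Reactants: 4 1-[4-(triisopropylsilyloxy)phenyl]butane-1,3-dione; 5 diethyl oxalate
Product: 7 ethyl 4-oxo-6-[4-(triisopropylsilyloxy)phenyl]-4H-pyran-2-carboxylate, via triketo ester 6 (not isolated)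
Conditions: LiN(iPr)2 (2.2 equiv), THF, −78 → 0 °C; added to 5 (3 equiv), THF, −78 °C; aq. HCl; then p-TsOH·H2O (cat.), toluene, 80 °C
Reagents that add atoms: none
Why: The 1,3-dianion of 4 is acylated at its terminal carbon by the oxalate (Claisen condensation), and acid-catalysed cyclodehydration of the 1,3,5-triketone 6 closes the 4-pyranone, the classical route to 6-arylcomanic esters.

Step 4
Reactants: 7 ethyl 4-oxo-6-[4-(triisopropylsilyloxy)phenyl]-4H-pyran-2-carboxylate
Product: 8 N-methoxy-N-methyl-4-oxo-6-[4-(triisopropylsilyloxy)phenyl]-4H-pyran-2-carboxamide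
Conditions: MeNHOMe·HCl, iPrMgCl, THF, −20 °C
Reagents that add atoms: N,O-dimethylhydroxylamine hydrochloride, CNOC.Cl
Why: Weinreb amide formation by aminolysis of the activated ester with the chloromagnesium amide should be fast at −20 °C, well below the temperature at which nitrogen nucleophiles open 4-pyranones.

Step 5
Reactants: 9 (R)-2-hydroxy-1,2,2-triphenylethyl acetate ((R)-HYTRA); 10 methacrolein
Product: 11 (R)-2-hydroxy-1,2,2-triphenylethyl (R)-3-hydroxy-4-methylpent-4-enoate
Conditions: LiN(iPr)2 (2.1 equiv), THF, −78 → 0 °C; then 10, THF/2-methylbutane, −120 °C; aq. NH4Cl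
Reagents that add atoms: none
Why: Auxiliary-controlled acetate aldol (HYTRA aldol): the doubly lithiated enolate adds 1,2 to the enal with the facial preference that this auxiliary shows for α-branched aldehydes, which corresponds to the R carbinol centre here, and the minor diastereomer should be removable by crystallisation or chromatography.

Step 6
Reactants: 11 (R)-2-hydroxy-1,2,2-triphenylethyl (R)-3-hydroxy-4-methylpent-4-enoate
Product: 12 (R)-2-hydroxy-1,2,2-triphenylethyl (R)-3-(tert-butyldimethylsilyloxy)-4-methylpent-4-enoate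
Conditions: TBSCl, imidazole, DMF, 23 °C
Reagents that add atoms: tert-butyldimethylsilyl chloride, CC(C)(C)[Si](C)(C)Cl
Why: Standard silylation protects the secondary allylic alcohol, while the tertiary diphenylcarbinol of the auxiliary is too hindered to react.

Step 7
Reactants: 12 (R)-2-hydroxy-1,2,2-triphenylethyl (R)-3-(tert-butyldimethylsilyloxy)-4-methylpent-4-enoate
Product: 13 (R)-3-(tert-butyldimethylsilyloxy)-4-methylpent-4-en-1-ol
Conditions: iBu2AlH (4 equiv), CH2Cl2, −78 → 0 °C; aq. potassium sodium tartrate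
Reagents that add atoms: none
Why: Hydride reduction of the ester gives the primary alcohol and releases the auxiliary as its diol (reductive auxiliary cleavage) without touching the silyl ether, the alkene or the stereocentre.

Step 8
Reactants: 13 (R)-3-(tert-butyldimethylsilyloxy)-4-methylpent-4-en-1-ol
Product: 14 (R)-5-bromo-3-(tert-butyldimethylsilyloxy)-2-methylpent-1-ene
Conditions: CBr4, PPh3, 2,6-lutidine, CH2Cl2, 0 °C
Reagents that add atoms: carbon tetrabromide, BrC(Br)(Br)Br
Why: Appel bromination converts the primary alcohol into the bromide under near-neutral conditions that spare the allylic silyl ether.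

Step 9
Reactants: 14 (R)-5-bromo-3-(tert-butyldimethylsilyloxy)-2-methylpent-1-ene; 8 N-methoxy-N-methyl-4-oxo-6-[4-(triisopropylsilyloxy)phenyl]-4H-pyran-2-carboxamide
Product: 16 (R)-4-(tert-butyldimethylsilyloxy)-5-methyl-1-{4-oxo-6-[4-(triisopropylsilyloxy)phenyl]-4H-pyran-2-yl}hex-5-en-1-one, via Grignard reagent 15 (not isolated)
Conditions: Mg, THF, 40 °C; then 8, THF, −78 → −40 °C; aq. NH4Cl
Reagents that add atoms: magnesium, [Mg] (ends in 15 only)
Why: Weinreb ketone synthesis: the primary Grignard reagent gives a chelated tetrahedral intermediate that releases the ketone only on work-up, and at −78 °C the amide on the electron-poor C2 position should react much faster than the vinylogous-ester carbonyl of the pyranone.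

Step 10
Reactants: 16 (R)-4-(tert-butyldimethylsilyloxy)-5-methyl-1-{4-oxo-6-[4-(triisopropylsilyloxy)phenyl]-4H-pyran-2-yl}hex-5-en-1-one
Product: 18 (R)-2-diazo-4-(tert-butyldimethylsilyloxy)-5-methyl-1-{4-oxo-6-[4-(triisopropylsilyloxy)phenyl]-4H-pyran-2-yl}hex-5-en-1-one, via trifluoroacetyl ketone 17 (not isolated)
Conditions: LiN(SiMe3)2, THF, −78 °C; CF3CO2CH2CF3; aq. HCl; then MsN3, Et3N, H2O (1 equiv), MeCN, 23 °C
Reagents that add atoms: 2,2,2-trifluoroethyl trifluoroacetate, O=C(OCC(F)(F)F)C(F)(F)F (ends in 17 only); methanesulfonyl azide, CS(=O)(=O)N=[N+]=[N-]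
Why: Detrifluoroacetylative diazo transfer (Regitz type): the only enolisable position is trifluoroacetylated through the lithium enolate, and the activated 1,3-dicarbonyl 17 takes up the diazo group with loss of the trifluoroacetyl group as the sulfonamide.

Step 11
Reactants: 19 chloroacetaldehyde
Product: 20 (Z)-(2-chloroethenyloxy)triisopropylsilane
Conditions: TIPSOTf, Et3N, Et2O, 0 → 23 °C
Reagents that add atoms: triisopropylsilyl trifluoromethanesulfonate, CC(C)[Si](OS(=O)(=O)C(F)(F)F)(C(C)C)C(C)C
Why: Soft enolisation and O-silylation of the acidified α-chloro aldehyde gives the 2-chlorovinyl silyl ether, expected mainly as the Z isomer (both isomers should converge in step 12).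

Step 12
Reactants: 20 (Z)-(2-chloroethenyloxy)triisopropylsilane
Product: 21 (triisopropylsilyloxy)ethyne
Conditions: LiN(iPr)2 (2.2 equiv), THF, −78 → 0 °C; aq. NH4Cl, −78 °C
Reagents that add atoms: none
Why: Dehydrochlorination of a 2-halovinyl ether with two equivalents of amide base (anti elimination, acetylide formation, protonation on quench) is the classical entry to alkoxyalkynes and is known for 2-halovinyl silyl ethers.

Step 13
Reactants: 18 (R)-2-diazo-4-(tert-butyldimethylsilyloxy)-5-methyl-1-{4-oxo-6-[4-(triisopropylsilyloxy)phenyl]-4H-pyran-2-yl}hex-5-en-1-one; 21 (triisopropylsilyloxy)ethyne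
Product: 26 (R)-8-[2-(tert-butyldimethylsilyloxy)-3-methylbut-3-enyl]-5-hydroxy-7-(triisopropylsilyloxy)-2-[4-(triisopropylsilyloxy)phenyl]-4H-chromen-4-one, via ketene 22 (not isolated), via cyclobutenone 23 (not isolated), via dienylketene 24 (not isolated), via dienone 25 (not isolated)
Conditions: 21 (3 equiv), hν (365 nm, Pyrex), ClCH2CH2Cl, 20 °C until 18 is consumed; then 80 °C (dark)
Reagents that add atoms: none
Why: Proposed new method: photochemical Wolff rearrangement of 18 shifts the pyranonyl group to the diazo carbon and gives ketene 22, whose carbonyl carbon is attacked by the unsubstituted, nucleophilic carbon of siloxyalkyne 21 to give cyclobutenone 23 by [2+2] cycloaddition; four-electron electrocyclic opening then gives dienylketene 24, and thermal six-electron electrocyclisation onto C3 of the pyranone followed by enolisation of 25 gives phenol 26. The closest known reaction type is the Danheiser benzannulation of aryl, heteroaryl and alkenyl α-diazo ketones with siloxyalkynes; a 4-pyranone has not been shown as the unsaturated partner, but its C2=C3 bond is a weakly delocalised enol-ether double bond that should enter the electrocyclisation more easily than a benzene bond. Ring A is closed by the 6π disrotatory electrocyclisation (C5–C4a) after C8a–C8 has been made by the 1,2-shift and C8–C7 and C6–C5 by the [2+2] step. No stereocentre is created in the product: the quaternary centre of 23 and C4a of 25 are transient, and the silylated carbinol centre is remote and untouched. The orientation of the [2+2] step is fixed by the polarisation of the siloxyalkyne, closure can occur only at C3 because the other neighbour of C2 is the ring oxygen, and Wolff shift must outrun 1,2-hydride shift, which direct irradiation at 20 °C without a metal carbenoid and an excess of alkyne should favour.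

Step 14
Reactants: 26 (R)-8-[2-(tert-butyldimethylsilyloxy)-3-methylbut-3-enyl]-5-hydroxy-7-(triisopropylsilyloxy)-2-[4-(triisopropylsilyloxy)phenyl]-4H-chromen-4-one
Product: 27 (R)-5,7-dihydroxy-8-(2-hydroxy-3-methylbut-3-enyl)-2-(4-hydroxyphenyl)-4H-chromen-4-one (CNP0315675.1)
Conditions: Bu4NF (4 equiv), AcOH (4 equiv), THF, 0 → 23 °C
Reagents that add atoms: none
Why: Fluoride-mediated desilylation cleaves the two aryl TIPS ethers and the secondary TBS ether in one operation, and the acetic acid buffer keeps the phenols protonated so that the allylic alcohol and the isopropenyl group see neither strong base nor acid.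

Compound list
1 | 4'-hydroxyacetophenone | CC(=O)c1ccc(O)cc1 | starting material
2 | 1-[4-(triisopropylsilyloxy)phenyl]ethan-1-one | CC(=O)c1ccc(O[Si](C(C)C)(C(C)C)C(C)C)cc1 | intermediate
3 | N-methoxy-N-methylacetamide | CC(=O)N(C)OC | starting material
4 | 1-[4-(triisopropylsilyloxy)phenyl]butane-1,3-dione | CC(=O)CC(=O)c1ccc(O[Si](C(C)C)(C(C)C)C(C)C)cc1 | intermediate
5 | diethyl oxalate | CCOC(=O)C(=O)OCC | starting material
6 | ethyl 2,4,6-trioxo-6-[4-(triisopropylsilyloxy)phenyl]hexanoate (not isolated) | CCOC(=O)C(=O)CC(=O)CC(=O)c1ccc(O[Si](C(C)C)(C(C)C)C(C)C)cc1 | intermediate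
7 | ethyl 4-oxo-6-[4-(triisopropylsilyloxy)phenyl]-4H-pyran-2-carboxylate | CCOC(=O)c1cc(=O)cc(-c2ccc(O[Si](C(C)C)(C(C)C)C(C)C)cc2)o1 | intermediate
8 | N-methoxy-N-methyl-4-oxo-6-[4-(triisopropylsilyloxy)phenyl]-4H-pyran-2-carboxamide | CON(C)C(=O)c1cc(=O)cc(-c2ccc(O[Si](C(C)C)(C(C)C)C(C)C)cc2)o1 | intermediate
9 | (R)-2-hydroxy-1,2,2-triphenylethyl acetate ((R)-HYTRA) | CC(=O)O[C@H](c1ccccc1)C(O)(c1ccccc1)c1ccccc1 | starting material
10 | methacrolein | C=C(C)C=O | starting material
11 | (R)-2-hydroxy-1,2,2-triphenylethyl (R)-3-hydroxy-4-methylpent-4-enoate | C=C(C)[C@H](O)CC(=O)O[C@H](c1ccccc1)C(O)(c1ccccc1)c1ccccc1 | intermediate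
12 | (R)-2-hydroxy-1,2,2-triphenylethyl (R)-3-(tert-butyldimethylsilyloxy)-4-methylpent-4-enoate | C=C(C)[C@H](O[Si](C)(C)C(C)(C)C)CC(=O)O[C@H](c1ccccc1)C(O)(c1ccccc1)c1ccccc1 | intermediate
13 | (R)-3-(tert-butyldimethylsilyloxy)-4-methylpent-4-en-1-ol | C=C(C)[C@H](O[Si](C)(C)C(C)(C)C)CCO | intermediate
14 | (R)-5-bromo-3-(tert-butyldimethylsilyloxy)-2-methylpent-1-ene | C=C(C)[C@H](O[Si](C)(C)C(C)(C)C)CCBr | intermediate
15 | (R)-[3-(tert-butyldimethylsilyloxy)-4-methylpent-4-en-1-yl]magnesium bromide (not isolated) | C=C(C)[C@H](O[Si](C)(C)C(C)(C)C)CC[Mg]Br | intermediate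
16 | (R)-4-(tert-butyldimethylsilyloxy)-5-methyl-1-{4-oxo-6-[4-(triisopropylsilyloxy)phenyl]-4H-pyran-2-yl}hex-5-en-1-one | C=C(C)[C@H](O[Si](C)(C)C(C)(C)C)CCC(=O)c1cc(=O)cc(-c2ccc(O[Si](C(C)C)(C(C)C)C(C)C)cc2)o1 | intermediate
17 | (4R)-4-(tert-butyldimethylsilyloxy)-5-methyl-1-{4-oxo-6-[4-(triisopropylsilyloxy)phenyl]-4H-pyran-2-yl}-2-(trifluoroacetyl)hex-5-en-1-one (C2 epimers and enol; not isolated) | C=C(C)[C@H](O[Si](C)(C)C(C)(C)C)CC(C(=O)C(F)(F)F)C(=O)c1cc(=O)cc(-c2ccc(O[Si](C(C)C)(C(C)C)C(C)C)cc2)o1 | intermediate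
18 | (R)-2-diazo-4-(tert-butyldimethylsilyloxy)-5-methyl-1-{4-oxo-6-[4-(triisopropylsilyloxy)phenyl]-4H-pyran-2-yl}hex-5-en-1-one | C=C(C)[C@H](O[Si](C)(C)C(C)(C)C)CC(=[N+]=[N-])C(=O)c1cc(=O)cc(-c2ccc(O[Si](C(C)C)(C(C)C)C(C)C)cc2)o1 | intermediate
19 | chloroacetaldehyde | O=CCCl | starting material
20 | (Z)-(2-chloroethenyloxy)triisopropylsilane | Cl/C=C\O[Si](C(C)C)(C(C)C)C(C)C | intermediate
21 | (triisopropylsilyloxy)ethyne | C#CO[Si](C(C)C)(C(C)C)C(C)C | intermediate
22 | ketene: (R)-4-(tert-butyldimethylsilyloxy)-5-methyl-2-{4-oxo-6-[4-(triisopropylsilyloxy)phenyl]-4H-pyran-2-yl}hexa-1,5-dien-1-one (not isolated) | C=C(C)[C@H](O[Si](C)(C)C(C)(C)C)CC(=C=O)c1cc(=O)cc(-c2ccc(O[Si](C(C)C)(C(C)C)C(C)C)cc2)o1 | intermediate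
23 | cyclobutenone: 4-[(R)-2-(tert-butyldimethylsilyloxy)-3-methylbut-3-enyl]-4-{4-oxo-6-[4-(triisopropylsilyloxy)phenyl]-4H-pyran-2-yl}-3-(triisopropylsilyloxy)cyclobut-2-en-1-one (both epimers at C4; not isolated) | C=C(C)[C@H](O[Si](C)(C)C(C)(C)C)CC1(c2cc(=O)cc(-c3ccc(O[Si](C(C)C)(C(C)C)C(C)C)cc3)o2)C(=O)C=C1O[Si](C(C)C)(C(C)C)C(C)C | intermediate
24 | dienylketene: (R,E)-6-(tert-butyldimethylsilyloxy)-7-methyl-4-{4-oxo-6-[4-(triisopropylsilyloxy)phenyl]-4H-pyran-2-yl}-3-(triisopropylsilyloxy)octa-1,3,7-trien-1-one, ketenyl group cis to the pyranone (not isolated) | C=C(C)[C@H](O[Si](C)(C)C(C)(C)C)C/C(c1cc(=O)cc(-c2ccc(O[Si](C(C)C)(C(C)C)C(C)C)cc2)o1)=C(O[Si](C(C)C)(C(C)C)C(C)C)/C=C=O | intermediate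
25 | dienone: 4a-H keto tautomer of 26, 8-[(R)-2-(tert-butyldimethylsilyloxy)-3-methylbut-3-enyl]-7-(triisopropylsilyloxy)-2-[4-(triisopropylsilyloxy)phenyl]-4aH-chromene-4,5-dione (both epimers at C4a; not isolated) | C=C(C)[C@H](O[Si](C)(C)C(C)(C)C)CC1=C2OC(c3ccc(O[Si](C(C)C)(C(C)C)C(C)C)cc3)=CC(=O)C2C(=O)C=C1O[Si](C(C)C)(C(C)C)C(C)C | intermediate
26 | (R)-8-[2-(tert-butyldimethylsilyloxy)-3-methylbut-3-enyl]-5-hydroxy-7-(triisopropylsilyloxy)-2-[4-(triisopropylsilyloxy)phenyl]-4H-chromen-4-one | C=C(C)[C@H](O[Si](C)(C)C(C)(C)C)Cc1c(O[Si](C(C)C)(C(C)C)C(C)C)cc(O)c2c(=O)cc(-c3ccc(O[Si](C(C)C)(C(C)C)C(C)C)cc3)oc12 | intermediate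
27 | (R)-5,7-dihydroxy-8-(2-hydroxy-3-methylbut-3-enyl)-2-(4-hydroxyphenyl)-4H-chromen-4-one (CNP0315675.1) | C=C(C)[C@H](O)Cc1c(O)cc(O)c2c(=O)cc(-c3ccc(O)cc3)oc12 | target

Total step count: 14.
Longest linear sequence: 8 steps (steps 5, 6, 7, 8, 9, 10, 13, 14; the pyranone branch through steps 1, 2, 3, 4, 9, 10, 13, 14 is equally long).

Steps most likely to fail

1. Step 13 (the proposed new method). What may go wrong: 1,2-hydride shift in the carbene instead of Wolff shift (giving the enone), photodegradation of the aryl pyranone chromophore, or failure of the six-electron closure onto the pyranone. The fallback uses only known reaction types, takes ring A from phloroglucinol and builds the side chain last; it sets out from 1 and comes back to the route at 27.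
   - 1 is C-ethoxycarbonylated (NaH, diethyl carbonate, Claisen condensation) to ethyl 3-(4-hydroxyphenyl)-3-oxopropanoate F1.
   - F1 is condensed with phloroglucinol (neat, 240 °C, Mentzer-type pyranone synthesis) to apigenin F2, which can also be bought.
   - Selective alkylation of the most acidic 7-OH (allyl bromide, K2CO3, DMF) gives 7-O-allylapigenin F3.
   - Aromatic Claisen rearrangement (N,N-diethylaniline, 200 °C) gives 8-allylapigenin F4; C8 is the expected site when the 5-OH is chelated, and any C6 isomer is separated.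
   - Silylation of the 7- and 4'-OH (TIPSCl, imidazole) gives 8-allyl-5-hydroxy-7,4'-bis(triisopropylsilyloxy)flavone F5.
   - Cross-metathesis with 2-methylbut-2-ene (second-generation Grubbs catalyst) gives the 8-prenyl flavone F6.
   - Shi epoxidation (D-fructose-derived ketone, KHSO5, K2CO3 buffer) gives the (R)-epoxide F7.
   - Al(OiPr)3-mediated isomerisation of the trisubstituted epoxide (toluene, reflux), which breaks only the tertiary C–O bond, gives the (R)-allylic alcohol F8.
   - Bu4NF/AcOH then gives 27.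

2. Step 9. What may go wrong: attack of the Grignard reagent on the pyranone (addition to the C4 carbonyl or conjugate addition) in competition with the amide, or incomplete Grignard formation. The fallback replaces the polar addition by a Fukuyama coupling; it sets out from 7 and 14 and comes back at 16.
   - 7 is converted with Me2AlSEt (from AlMe3 and EtSH, CH2Cl2) into the S-ethyl thioester F9.
   - 14 is converted with zinc dust and LiCl (THF, 50 °C) into the alkylzinc bromide F10.
   - PdCl2(PPh3)2-catalysed coupling of F9 with F10 (toluene/THF, 23 °C) gives 16; the organozinc reagent does not add to pyranone carbonyls.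

3. Step 3. What may go wrong: proton transfer from the acidic product to the dianion (incomplete acylation), or loss of the aryl silyl ether during the acid cyclodehydration. The fallback uses equilibrium Claisen chemistry on the free phenol and silylates last; it sets out from 1 and comes back at 7.
   - 1 with NaH and ethyl acetate gives 1-(4-hydroxyphenyl)butane-1,3-dione F11.
   - F11 with diethyl oxalate (5) and excess NaOEt in ethanol gives the triketo ester F12.
   - F12 is cyclised with HCl in ethanol to ethyl 6-(4-hydroxyphenyl)-4-oxo-4H-pyran-2-carboxylate F13.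
   - TIPSCl/imidazole then gives 7.

Further compounds
F1 | step 13 | ethyl 3-(4-hydroxyphenyl)-3-oxopropanoate | CCOC(=O)CC(=O)c1ccc(O)cc1
F2 | step 13 | apigenin (5,7-dihydroxy-2-(4-hydroxyphenyl)-4H-chromen-4-one) | O=c1cc(-c2ccc(O)cc2)oc2cc(O)cc(O)c12
F3 | step 13 | 7-(allyloxy)-5-hydroxy-2-(4-hydroxyphenyl)-4H-chromen-4-one | C=CCOc1cc(O)c2c(=O)cc(-c3ccc(O)cc3)oc2c1
F4 | step 13 | 8-allyl-5,7-dihydroxy-2-(4-hydroxyphenyl)-4H-chromen-4-one | C=CCc1c(O)cc(O)c2c(=O)cc(-c3ccc(O)cc3)oc12
F5 | step 13 | 8-allyl-5-hydroxy-7-(triisopropylsilyloxy)-2-[4-(triisopropylsilyloxy)phenyl]-4H-chromen-4-one | C=CCc1c(O[Si](C(C)C)(C(C)C)C(C)C)cc(O)c2c(=O)cc(-c3ccc(O[Si](C(C)C)(C(C)C)C(C)C)cc3)oc12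
F6 | step 13 | 5-hydroxy-8-(3-methylbut-2-enyl)-7-(triisopropylsilyloxy)-2-[4-(triisopropylsilyloxy)phenyl]-4H-chromen-4-one | CC(C)=CCc1c(O[Si](C(C)C)(C(C)C)C(C)C)cc(O)c2c(=O)cc(-c3ccc(O[Si](C(C)C)(C(C)C)C(C)C)cc3)oc12
F7 | step 13 | (R)-8-[(3,3-dimethyloxiran-2-yl)methyl]-5-hydroxy-7-(triisopropylsilyloxy)-2-[4-(triisopropylsilyloxy)phenyl]-4H-chromen-4-one | CC1(C)O[C@@H]1Cc2c(O[Si](C(C)C)(C(C)C)C(C)C)cc(O)c3c(=O)cc(-c4ccc(O[Si](C(C)C)(C(C)C)C(C)C)cc4)oc23
F8 | step 13 | (R)-5-hydroxy-8-(2-hydroxy-3-methylbut-3-enyl)-7-(triisopropylsilyloxy)-2-[4-(triisopropylsilyloxy)phenyl]-4H-chromen-4-one | C=C(C)[C@H](O)Cc1c(O[Si](C(C)C)(C(C)C)C(C)C)cc(O)c2c(=O)cc(-c3ccc(O[Si](C(C)C)(C(C)C)C(C)C)cc3)oc12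
F9 | step 9 | S-ethyl 4-oxo-6-[4-(triisopropylsilyloxy)phenyl]-4H-pyran-2-carbothioate | CCSC(=O)c1cc(=O)cc(-c2ccc(O[Si](C(C)C)(C(C)C)C(C)C)cc2)o1
F10 | step 9 | (R)-[3-(tert-butyldimethylsilyloxy)-4-methylpent-4-en-1-yl]zinc bromide | C=C(C)[C@H](O[Si](C)(C)C(C)(C)C)CC[Zn]Br
F11 | step 3 | 1-(4-hydroxyphenyl)butane-1,3-dione | CC(=O)CC(=O)c1ccc(O)cc1
F12 | step 3 | ethyl 6-(4-hydroxyphenyl)-2,4,6-trioxohexanoate | CCOC(=O)C(=O)CC(=O)CC(=O)c1ccc(O)cc1
F13 | step 3 | ethyl 6-(4-hydroxyphenyl)-4-oxo-4H-pyran-2-carboxylate | CCOC(=O)c1cc(=O)cc(-c2ccc(O)cc2)o1
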